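I decided to count these flasks in halvings of the X still present, not in hours, so that the question about Thursday's flask becomes a count.

| setting | Saturday's | Friday's | Wednesday's | Tuesday's | Thursday's |
|---|---|---|---|---|---|
| X | 1.00 M | 0.400 M | 1.00 M | 1.00 M | 1.00 M |
| Z | 0.00200 M | 0.00200 M | 0.00600 M | 0.00200 M | 0.00200 M |
| L |  |  |  | 0.500 M |  |
| time |  |  |  |  | 15 h |

| Saturday's run: time / h | Saturday's run: [L] / M | Friday's run: time / h | Friday's run: [L] / M | Wednesday's run: time / h | Wednesday's run: [L] / M | Tuesday's run: time / h | Tuesday's run: [L] / M |
|---|---|---|---|---|---|---|---|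
| 1.0 | 0.236 | 1.0 | 0.096 | 1.0 | 0.569 | 1.0 | 0.734 |
| 2.0 | 0.414 | 2.0 | 0.165 | 2.0 | 0.810 | 2.0 | 0.912 |
| 3.0 | 0.553 | 3.0 | 0.218 | 3.0 | 0.925 | 3.0 | 1.044 |
| 4.0 | 0.659 | 4.0 | 0.264 | 4.0 | 0.961 | 4.0 | 1.160 |
| 5.0 | 0.735 | 5.0 | 0.296 | 5.0 | 0.983 | 5.0 | 1.238 |

(readings scatter by 0.003 M)

* apparent order in [X] of the starting rate, round the charge of the Saturday's run (the rate where two percent of its X have turned into L) (one fixed amount of L, the same in the runs compared)
* apparent order in [Z] of the starting rate, round the charge of the Saturday's run (the rate where two percent of its X have turned into L)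
* the Friday's run starts with 0.600 M less of X than the Saturday's run, and with no L. Compared where both hold the same amount of X, once fifteen percent of what the Friday's run was charged with has turned into L, is the Friday's run faster, slower or alike (within a tenth)?
* L in the Thursday's run at 15 h, as a share of the X charged

- Overall: X -> L, with Z as catalyst.
- Constant volume, constant temperature.
- An order is taken over about fifteen percent of the charge, up and down.

In the first hour, Saturday's flask, where catalyst Z turns X into L, made 0.236 M of L. Tuesday's flask, charged with 0.500 M of L, made 0.234 M, so with a scatter of 0.003 M I could read no effect of the added L.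

For the middle of the run I defined τ, the time in which a flask loses half of the X it holds at that moment, a pseudo-first-order half-life at fixed Z. Saturday's flask held 0.265 M of X at 5.0 h, which gave τ = 2.61 h. Friday's flask, charged with 0.400 M of X, gave 2.57 h from its own reading at 5.0 h. This is alike within the tenth asked, so I took the order in X as about one and Friday's flask as alike at equal X.

Wednesday's flask, with 0.00600 M of Z, gave τ = 0.835 h from its reading at 2.0 h. The slope in Z between the two charges was therefore 1.04. That is an average across the whole interval, and I had no reading between the two charges to show the slope at Saturday's charge.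

Thursday's flask has Saturday's charge, so its 15 h is 5.75 halvings. Putting each halving back in leaves 0.0186 M of X, which is 6.20 times the scatter, and that remainder is what to watch at the end. My share of L was 98.1%.

The forecast gave 1 in X, 1.04 in Z, alike, and 98.2% where I had 98.1%, calling the order in Z “nearly first order, perhaps with a trace of poison”.

The flask gave 1.0 in X, 1.8 in Z, alike, and 98.2%.

    2 Z ⇌ Z2, settled at all times (464.0 L mol⁻¹)
    Z + X → L + Z (457.2 L mol⁻¹ h⁻¹)
    X → L (0.02408 h⁻¹)
    Z + Xi → Xo

My reckoning and the flask part on Z: round Saturday's charge the order is 1.8, against my slope of 1.04 across the tripling. Xi, there from the start, takes 0.00121 M of Z at once, out of the 0.00200 M in Saturday's flask. The 98.2% in Thursday's flask is 5.80 halvings, against my 5.75. Friday's flask reached half its charge in 2.60 h, against τ of 2.61 h.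

(The numbers in the tables were computed for substances that don't exist; the scatter is artificial.)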